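## Structural features

The target is a depside built from two benzene rings and no other ring. Ring A is a 2,4-dimethoxy-6-propylbenzoyl unit (C1 carries the carbonyl, C2 and C4 the methoxy groups, C6 the propyl chain). Ring B is a benzoic acid with the carboxyl on C1, a free hydroxyl on C2 and a pentyl chain on C6. The rings are joined only by an ester bridge from the ring A carbonyl carbon to the oxygen on C4 of ring B. There is no stereocentre, so the problem is one of regiochemistry and reactivity alone. The fragile points are the aryl ester (cleaved by hydroxide, alkoxide and amines), the salicylic acid of ring B (chelating, and liable to decarboxylate when heated in acid) and the electron-rich ring A (open to halogenating agents and carbocations). The real difficulty is the ester: its carbonyl carbon is shielded by the C2 methoxy and C6 propyl groups, so addition–elimination there is slow, and a conventional ring B partner would carry two phenolic oxygens, O2 and O4, that must be told apart. The key step exploits the fact that C4 of ring B is the only ring B carbon lying between two C–H positions (C3 and C5). Boron can therefore be placed there by sterically ruled C–H borylation, and the C4–O bond is then made at this open carbon by copper-mediated arylation of the ring A carboxylate, three atoms from the congested centre. O2 and the ring B carboxyl then need only passive masks, a methoxymethyl (MOM) ether and a tert-butyl ester, which contain no aromatic C–H bond and leave under one acid treatment.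

## Logic of the disconnections

**17 to 16.** No skeletal bond is cut. The carboxyl O–H and the O2–H of 17 are traced back to an O–tert-butyl and an O–CH2OCH3 bond in 16. A free salicylic acid would bind copper and offer two competing oxygen nucleophiles in the coupling, and benzyl masks would be borylated. The gain is a single final operation. The demand is an acidolysis that spares the aryl ester and does not let the released cations alkylate ring A.

**16 to 15 and 10.** The bond cut is C4(ring B)–O of the ester, not the usual acyl–O bond. Cutting here moves bond formation from the shielded acyl carbon to an aryl carbon with hydrogen on both sides, and gives two monocyclic fragments of similar size. The forward step must transfer the carboxylate to the aryl group faster than hydroxide or a proton, which requires boron at C4 only and no other free nucleophile.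

**10 to 7 and 8 (through 9).** The bond cut is C4–B. C4–H is the only ring B hydrogen without an ortho neighbour, so a sterically controlled catalyst can find it. The gain is large: ring B needs no oxygen at C4 beforehand and O2 and O4 never have to be differentiated. The demand is a catalyst indifferent to the acetal and ester oxygens, and a release of pinacol from 9 mild enough for both acid-labile masks.

**7 to 6.** The O–CH2 bond of the acetal is cut. The forward step must alkylate a phenol that is hydrogen-bonded to the neighbouring ester.

**6 to 5.** Two C–H bonds are restored (retro-dehydrogenation). A non-aromatic ring opens the way to carbonyl-based ring construction. The oxidant must stop at the phenol and leave the tert-butyl ester alone.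

**5 to 1 and 2 (through 3 and 4).** The ring bonds C1–C6 (conjugate addition) and C3–C4 (aldol condensation) are cut. This gives two cheap eight-carbon pieces that already hold all sixteen carbons, the pentyl chain and the tert-butyl ester. The forward step needs 1,4-addition rather than 1,2-addition to the enal, and dehydration without loss of the ester.

**15 to 14.** The carboxyl C–OH bond is cut back to an aldehyde. The oxidation must work at a di-ortho-substituted aldehyde without chlorinating ring A.

**14 to 12 (through 13).** The ring–CHO bond is cut. The formylation must go to the carbon between propyl and methoxy (para to the other methoxy), not to the carbon between the two methoxy groups.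

**12 to 11.** The aryl–propyl bond is cut, which leads to a commercial aryl bromide and a propyl Grignard reagent in one step. The coupling must deliver the propyl group unrearranged.

## Other disconnections considered

**Alternative 1:** Biomimetic aldol folding.
- **Cut:** the ring A bond between the carboxyl-bearing carbon and the propyl-bearing carbon. Ring A becomes an open 3,5,7-trioxodecanoyl chain carried as the O4 ester A2 of the ring B phenol A3.
- **Forward key step:** mild base lets the C2 methylene of A2 add to the C7 ketone; dehydration and enolization would give the dihydroxy depside A1.
- **In favour:** the ester is formed while the acyl group is an unhindered chain, so the hindered esterification never arises. No metal is used. The benzyl masks allow a neutral hydrogenolytic end-game, which is milder than the acid deprotection of the chosen plan; on this point the alternative is the better.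
- **Against:** A2 is laborious to assemble and can fold in other ways. Claisen-type C-acylation and pyranone formation both expel A3, because an aryl ester is an activated acyl donor. A1 then needs double O-methylation of ring A, with one hydroxyl hydrogen-bonded to the ester carbonyl, under base that the depside must survive. A3 requires O2 benzylated and O4 free, the reverse of the innate reactivity of a 2,4-dihydroxybenzoate.
- **Comparison:** on structure it reaches the same skeleton. On mechanism it trades a C–O coupling for a ring-forming aldol whose chemoselectivity is less secure. On step economy it should be clearly longer.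

**Alternative 2:** Three-component carbonylation.
- **Cut:** both bonds at the ester carbonyl carbon.
- **Forward key step:** the aryl iodide A5, carbon monoxide and A3 are joined by Pd(OAc)2, Xantphos and triethylamine to give A4.
- **In favour:** it is highly convergent. The hindered ester is formed at an acylpalladium centre, not by attack on an acid chloride, so on avoiding addition–elimination at the shielded carbon it is the equal of the chosen plan. A5 should come from 12 in one iodination, two steps fewer than 15; on the ring A side it is the better. Hydrogenolysis of A4 is again a gentler end-game.
- **Against:** A3 demands the same O2/O4 differentiation and a 4-oxygenated ring B made separately. Carbon monoxide insertion into a di-ortho-substituted, electron-rich arylpalladium is slow, and phenols are weak partners in such carbonylations, so direct C–O coupling and reduction of A5 may compete. A toxic gas under pressure is needed.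
- **Comparison:** ring A is shorter and ring B longer, so the overall count is about equal or higher. The mechanism is no more certain than the chosen coupling.

**Alternative 3:** Diels–Alder benzannulation.
- **Cut:** two ring A bonds, from the carboxyl-bearing carbon to the methoxy-bearing carbon and from the propyl-bearing carbon to its CH neighbour.
- **Forward key step:** the hex-2-ynoate ester A7 of A3 reacts thermally with the diene A8; loss of methanol and desilylation would give A6.
- **In favour:** the ester is made from an unhindered alkynoic acid. Ring A arises in one step with its two oxygens already differentiated, and regiochemistry is fixed by diene polarization; on these points it is the equal or the better.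
- **Against:** a 3-alkyl-substituted alkynoate is a sluggish dienophile and needs prolonged heating, while A8 is thermally and hydrolytically labile. A6 needs one more O-methylation. A3 is again required.
- **Comparison:** the mechanism is concerted and sound, and the structural outcome is the same. Step economy is worse because of A3 and the added methylation, and the cycloaddition is the less dependable key step.

Key step: step 8

Remark on the chemistry: 3, 4 and 5 are racemic diastereomer mixtures (5 also a keto–enol mixture). Their SMILES carry no stereodescriptors because both centres become sp2 in step 2; the target has no stereocentre.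

Remark on the design: the connectivity of the target, both coupling partners and the coupling product is consistent and needs no correction. Two changes are made to the plan. Boron enters the coupling as the free boronic acid 10, released in the same flask from the pinacol ester 9, because pinacol retards aryl transfer to copper. The propyl group is attached to ring A by one cross-coupling from 11.

## Steps

Step 1
Reactants: 1 tert-butyl acetoacetate; 2 (E)-oct-2-enal
Product: 5 tert-butyl 2-oxo-6-pentylcyclohex-3-ene-1-carboxylate (racemic; epimer and enol mixture), via keto aldehyde 3 (not isolated), via hydroxy ketone 4 (not isolated)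
Conditions: t-BuOK (0.2 equiv), t-BuOH/THF, 0 °C → rt, then 50 °C; aq NH4Cl
Reagents that add atoms: none
Why: Robinson-type annulation: Michael addition of the acetoacetate enolate to the enal β-carbon gives 3, the methyl ketone enolate closes on the aldehyde in the only strain-free aldol mode to give 4, and E1cB loss of water gives the enone, held as its stabilized enolate. tert-Butoxide matches the ester, so transesterification is impossible, and the two racemic stereocentres are erased in step 2.

Step 2
Reactants: 5 tert-butyl 2-oxo-6-pentylcyclohex-3-ene-1-carboxylate
Product: 6 tert-butyl 2-hydroxy-6-pentylbenzoate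
Conditions: DDQ (1.3 equiv), toluene, 80 °C
Reagents that add atoms: none
Why: Quinone dehydrogenation: hydride abstraction from C6 of the enol tautomer gives an oxygen-stabilized cation that loses a proton to the arene, driven by aromaticity and the salicylate hydrogen bond. The neutral medium spares the tert-butyl ester, and the pentyl chain is meta to the hydroxyl, so no quinone methide can form.

Step 3
Reactants: 6 tert-butyl 2-hydroxy-6-pentylbenzoate
Product: 7 tert-butyl 2-(methoxymethoxy)-6-pentylbenzoate
Conditions: NaH (1.3 equiv), THF, 0 °C; MOMCl (1.3 equiv), 0 °C → rt; aq NH3 quench (closed handling, carcinogenic reagent)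
Reagents that add atoms: chloromethyl methyl ether, COCCl
Why: Williamson-type O-alkylation: full deprotonation breaks the phenol–ester hydrogen bond and the α-chloro ether alkylates even a hindered phenoxide. The acetal has no aromatic C–H bond, is inert to the iridium and copper steps, and falls to the same acid as the ester.

Step 4
Reactants: 7 tert-butyl 2-(methoxymethoxy)-6-pentylbenzoate; 8 bis(pinacolato)diboron
Product: 10 [4-(tert-butoxycarbonyl)-3-(methoxymethoxy)-5-pentylphenyl]boronic acid, via pinacol boronate 9 (not isolated)
Conditions: [Ir(OMe)(cod)]2 (1.5 mol%), 4,4'-di-tert-butyl-2,2'-bipyridine (3 mol%), 8 (1.0 equiv), THF, 80 °C; evaporate; NaIO4 (3 equiv), NH4OAc (3 equiv), acetone/H2O, rt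
Reagents that add atoms: water, O
Why: Sterically governed iridium-catalysed aromatic C–H borylation: the tris(boryl) complex of trivalent iridium activates only C–H bonds without an ortho substituent, and in 7 only C4–H qualifies (C3 is next to the acetal oxygen, C5 next to pentyl). Periodate then destroys the pinacol released in the buffered hydrolysis equilibrium and so pulls 9 over to the boronic acid without acid strong enough to touch the acetal or the ester.

Step 5
Reactants: 11 1-bromo-3,5-dimethoxybenzene
Product: 12 1,3-dimethoxy-5-propylbenzene
Conditions: n-PrMgBr (1.3 equiv), NiCl2(dppp) (2 mol%), THF, 0 °C → 50 °C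
Reagents that add atoms: n-propylmagnesium bromide, CCC[Mg]Br
Why: Kumada coupling: oxidative addition of the aryl bromide to zerovalent nickel, transmetalation and reductive elimination. The chelating diphosphine makes reductive elimination faster than β-hydride elimination, so the propyl group should arrive unrearranged.

Step 6
Reactants: 12 1,3-dimethoxy-5-propylbenzene
Product: 14 2,4-dimethoxy-6-propylbenzaldehyde, via iminium salt 13 (not isolated)
Conditions: POCl3 (1.3 equiv), DMF, 0 °C → 70 °C; then ice-water, rt
Reagents that add atoms: N,N-dimethylformamide, CN(C)C=O; water, O
Why: Vilsmeier–Haack formylation: the chloroiminium ion attacks the carbon para to one methoxy and ortho to the other, the usual preference of 5-alkylresorcinol dimethyl ethers over the doubly ortho carbon between the two methoxy groups. The two favoured carbons are equivalent by symmetry, and water hydrolyses 13 to the aldehyde.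

Step 7
Reactants: 14 2,4-dimethoxy-6-propylbenzaldehyde
Product: 15 2,4-dimethoxy-6-propylbenzoic acid
Conditions: NaClO2 (3 equiv), NaH2PO4 (3 equiv), 2-methyl-2-butene (10 equiv), t-BuOH/THF/H2O, 0 °C → rt
Reagents that add atoms: sodium chlorite, [Na+].[O-]Cl=O
Why: Pinnick oxidation: chlorous acid adds to the aldehyde and the adduct fragments to the acid and hypochlorous acid, a pathway little affected by di-ortho substitution. The alkene intercepts hypochlorous acid before it can chlorinate ring A.

Step 8
Reactants: 15 2,4-dimethoxy-6-propylbenzoic acid; 10 [4-(tert-butoxycarbonyl)-3-(methoxymethoxy)-5-pentylphenyl]boronic acid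
Product: 16 tert-butyl 4-[(2,4-dimethoxy-6-propylbenzoyl)oxy]-2-(methoxymethoxy)-6-pentylbenzoate
Conditions: 15 (1.5 equiv), Cu(OTf)2 (0.5 equiv), pyridine (3 equiv), powdered 4 Å molecular sieves, EtOAc, dry air, 50 °C
Reagents that add atoms: none
Why: This is a Chan–Lam-type oxidative coupling of a carboxylic acid with an arylboronic acid, the closest known reaction type. Pyridine deprotonates 15 and the carboxylate binds divalent copper; the aryl group of 10 then passes from boron to copper through an oxygen-bridged Cu–O–B contact. The divalent copper aryl carboxylate is oxidized, by a second divalent copper or by air, to a trivalent copper species that forms the C4–O bond by reductive elimination, and air returns monovalent copper to the divalent state so that Cu(OTf)2 turns over. No ring is closed and no stereocentre is formed. The selectivity needed is acyloxylation at C4 in preference to hydroxylation, protodeboronation and biaryl formation. It is secured because the carboxylate is the only nucleophile on copper (O2 is an acetal and the ring B carboxyl a tert-butyl ester), boron sits only at C4, the sieves remove water and the acid is in excess. Steric demand is low, since the two ortho groups of 15 lie three atoms from the forming bond and C4 of 10 has hydrogen on both sides. Polarity is reversed with respect to a classical esterification, so no nucleophile has to attack the shielded acyl carbon.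

Step 9
Reactants: 16 tert-butyl 4-[(2,4-dimethoxy-6-propylbenzoyl)oxy]-2-(methoxymethoxy)-6-pentylbenzoate
Product: 17 4-[(2,4-dimethoxy-6-propylbenzoyl)oxy]-2-hydroxy-6-pentylbenzoic acid
Conditions: TFA/CH2Cl2 (1:4), H2O (5 equiv), 0 °C → 10 °C; evaporate cold from toluene
Reagents that add atoms: none
Why: Acidolysis: the tert-butyl ester ionizes by alkyl–oxygen cleavage, which is independent of crowding at the acyl carbon, and the acetal leaves through the methoxymethyl oxocarbenium ion. The depside ester would need acyl–oxygen cleavage, which dilute cold TFA should not bring about, and water takes up the cations before they can alkylate ring A.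

## Compound list

1 | tert-butyl acetoacetate | CC(=O)CC(=O)OC(C)(C)C | starting material
2 | (E)-oct-2-enal | CCCCC/C=C/C=O | starting material
3 | tert-butyl 2-acetyl-3-(2-oxoethyl)octanoate (diastereomer mixture, not isolated) | CCCCCC(CC=O)C(C(C)=O)C(=O)OC(C)(C)C | intermediate
4 | tert-butyl 4-hydroxy-2-oxo-6-pentylcyclohexane-1-carboxylate (diastereomer mixture, not isolated) | CCCCCC1CC(O)CC(=O)C1C(=O)OC(C)(C)C | intermediate
5 | tert-butyl 2-oxo-6-pentylcyclohex-3-ene-1-carboxylate (racemic, epimer and enol mixture) | CCCCCC1CC=CC(=O)C1C(=O)OC(C)(C)C | intermediate
6 | tert-butyl 2-hydroxy-6-pentylbenzoate | CCCCCc1cccc(O)c1C(=O)OC(C)(C)C | intermediate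
7 | tert-butyl 2-(methoxymethoxy)-6-pentylbenzoate | CCCCCc1cccc(OCOC)c1C(=O)OC(C)(C)C | intermediate
8 | bis(pinacolato)diboron | CC1(C)OB(OC1(C)C)B1OC(C)(C)C(C)(C)O1 | starting material
9 | tert-butyl 2-(methoxymethoxy)-6-pentyl-4-(4,4,5,5-tetramethyl-1,3,2-dioxaborolan-2-yl)benzoate (not isolated) | CCCCCc1cc(B2OC(C)(C)C(C)(C)O2)cc(OCOC)c1C(=O)OC(C)(C)C | intermediate
10 | [4-(tert-butoxycarbonyl)-3-(methoxymethoxy)-5-pentylphenyl]boronic acid | CCCCCc1cc(B(O)O)cc(OCOC)c1C(=O)OC(C)(C)C | intermediate
11 | 1-bromo-3,5-dimethoxybenzene | COc1cc(Br)cc(OC)c1 | starting material
12 | 1,3-dimethoxy-5-propylbenzene | CCCc1cc(OC)cc(OC)c1 | intermediate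
13 | N-[(2,4-dimethoxy-6-propylphenyl)methylidene]-N-methylmethanaminium dichlorophosphate (not isolated) | CCCc1cc(OC)cc(OC)c1C=[N+](C)C.[O-]P(=O)(Cl)Cl | intermediate
14 | 2,4-dimethoxy-6-propylbenzaldehyde | CCCc1cc(OC)cc(OC)c1C=O | intermediate
15 | 2,4-dimethoxy-6-propylbenzoic acid | CCCc1cc(OC)cc(OC)c1C(=O)O | intermediate
16 | tert-butyl 4-[(2,4-dimethoxy-6-propylbenzoyl)oxy]-2-(methoxymethoxy)-6-pentylbenzoate | CCCCCc1cc(OC(=O)c2c(CCC)cc(OC)cc2OC)cc(OCOC)c1C(=O)OC(C)(C)C | intermediate
17 | 4-[(2,4-dimethoxy-6-propylbenzoyl)oxy]-2-hydroxy-6-pentylbenzoic acid | CCCCCc1cc(OC(=O)c2c(CCC)cc(OC)cc2OC)cc(O)c1C(=O)O | target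

## Step count and least certain steps

Total: 9 steps. Longest linear sequence: 6 steps (1, 2, 3, 4, 8, 9). The ring A branch (5, 6, 7) joins at step 8.

**Step 8 (key step).** Aryl transfer from boron to copper may lag behind loss of the boron group by protonolysis, copper-mediated hydroxylation by residual water, or homocoupling. The bulky, electron-rich carboxylate may also slow the reductive elimination. The fallback sets out from 10 and 15 and returns at 16 with normal polarity at the open phenol. Oxidation of 10 with aqueous H2O2 in THF at 0 °C should give tert-butyl 4-hydroxy-2-(methoxymethoxy)-6-pentylbenzoate F1. Oxalyl chloride with catalytic DMF in CH2Cl2 should turn 15 into 2,4-dimethoxy-6-propylbenzoyl chloride F2. The sodium phenoxide of F1 (NaH, THF, 0 °C → rt) is then acylated by F2, which reacts through an acylium-like pathway, to give 16. O4 remains uniquely defined because it derives from the C4 boron.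

**Step 2.** Hydride abstraction from the crowded tertiary C6–H may be slow, and the quinone may instead add to the dienol, so that material is lost before aromatization. The fallback sets out from 5 and returns at 6 by halogenation–elimination. NBS in CH2Cl2 at 0 °C should brominate C1 to give tert-butyl 1-bromo-2-oxo-6-pentylcyclohex-3-ene-1-carboxylate F3. LiBr and Li2CO3 in DMF at 80 °C then epimerize the bromide and eliminate HBr across C1–C6, and the dienone tautomerizes to 6.

**Step 1.** The enolate may attack the aldehyde carbon instead (condensation followed by electrocyclization to a pyran), the enal may self-condense under alkoxide, or the sequence may stall at the aldol stage. The fallback sets out from 1 and 2 and returns at 5 by iminium activation of the enal. α,α-Diphenylprolinol trimethylsilyl ether (10 mol%, either enantiomer) with benzoic acid in toluene at rt should direct clean 1,4-addition and aldol closure to 4, which is isolated. MsCl and Et3N in CH2Cl2 then give tert-butyl 4-(methanesulfonyloxy)-2-oxo-6-pentylcyclohexane-1-carboxylate F4, which eliminates in the same flask to 5 without any acid.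

**Step 4.** The borylation itself follows a firm steric rule. The weak part is the release of boron from pinacol, which may be incomplete, or the loss of the boron group during the aqueous oxidative stage; the boronic acid is also awkward to purify. The fallback sets out from 9 (isolated by chromatography) and returns at 10. KHF2 in MeOH/H2O should give potassium [4-(tert-butoxycarbonyl)-3-(methoxymethoxy)-5-pentylphenyl]trifluoroborate F5, purified by precipitation, and hydrolysis on wet silica gel in EtOAc/H2O then gives 10.

**Step 9.** The tert-butyl and methoxymethyl cations, or formaldehyde, may alkylate ring A. Acetal cleavage may be slow at low temperature, and forcing it invites decarboxylation of the salicylic acid. The fallback sets out from 16 and returns at 17 in two orthogonal stages. ZnBr2 with n-PrSH in CH2Cl2 at 0 °C transfers the acetal carbon to sulfur and should give tert-butyl 4-[(2,4-dimethoxy-6-propylbenzoyl)oxy]-2-hydroxy-6-pentylbenzoate F6 without a free electrophile. Cold TFA/CH2Cl2 then has only the tert-butyl ester to remove.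

## Further compounds

F1 | step 8 | tert-butyl 4-hydroxy-2-(methoxymethoxy)-6-pentylbenzoate | CCCCCc1cc(O)cc(OCOC)c1C(=O)OC(C)(C)C
F2 | step 8 | 2,4-dimethoxy-6-propylbenzoyl chloride | CCCc1cc(OC)cc(OC)c1C(Cl)=O
F3 | step 2 | tert-butyl 1-bromo-2-oxo-6-pentylcyclohex-3-ene-1-carboxylate | CCCCCC1CC=CC(=O)C1(Br)C(=O)OC(C)(C)C
F4 | step 1 | tert-butyl 4-(methanesulfonyloxy)-2-oxo-6-pentylcyclohexane-1-carboxylate | CCCCCC1CC(OS(C)(=O)=O)CC(=O)C1C(=O)OC(C)(C)C
F5 | step 4 | potassium [4-(tert-butoxycarbonyl)-3-(methoxymethoxy)-5-pentylphenyl]trifluoroborate | CCCCCc1cc([B-](F)(F)F)cc(OCOC)c1C(=O)OC(C)(C)C.[K+]
F6 | step 9 | tert-butyl 4-[(2,4-dimethoxy-6-propylbenzoyl)oxy]-2-hydroxy-6-pentylbenzoate | CCCCCc1cc(OC(=O)c2c(CCC)cc(OC)cc2OC)cc(O)c1C(=O)OC(C)(C)C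
A1 | alternative 1 | benzyl 2-(benzyloxy)-4-[(2,4-dihydroxy-6-propylbenzoyl)oxy]-6-pentylbenzoate | CCCCCc1cc(OC(=O)c2c(CCC)cc(O)cc2O)cc(OCc2ccccc2)c1C(=O)OCc1ccccc1
A2 | alternative 1 | benzyl 2-(benzyloxy)-6-pentyl-4-[(3,5,7-trioxodecanoyl)oxy]benzoate | CCCCCc1cc(OC(=O)CC(=O)CC(=O)CC(=O)CCC)cc(OCc2ccccc2)c1C(=O)OCc1ccccc1
A3 | alternative 1 | benzyl 2-(benzyloxy)-4-hydroxy-6-pentylbenzoate | CCCCCc1cc(O)cc(OCc2ccccc2)c1C(=O)OCc1ccccc1
A4 | alternative 2 | benzyl 2-(benzyloxy)-4-[(2,4-dimethoxy-6-propylbenzoyl)oxy]-6-pentylbenzoate | CCCCCc1cc(OC(=O)c2c(CCC)cc(OC)cc2OC)cc(OCc2ccccc2)c1C(=O)OCc1ccccc1
A5 | alternative 2 | 1-iodo-2,4-dimethoxy-6-propylbenzene | CCCc1cc(OC)cc(OC)c1I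
A6 | alternative 3 | benzyl 2-(benzyloxy)-4-[(4-hydroxy-2-methoxy-6-propylbenzoyl)oxy]-6-pentylbenzoate | CCCCCc1cc(OC(=O)c2c(CCC)cc(O)cc2OC)cc(OCc2ccccc2)c1C(=O)OCc1ccccc1
A7 | alternative 3 | benzyl 2-(benzyloxy)-4-(hex-2-ynoyloxy)-6-pentylbenzoate | CCCCCc1cc(OC(=O)C#CCCC)cc(OCc2ccccc2)c1C(=O)OCc1ccccc1
A8 | alternative 3 | 1,1-dimethoxy-3-(trimethylsilyloxy)buta-1,3-diene | COC(OC)=CC(=C)O[Si](C)(C)C
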